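Remark on conventions: intermediates carry the gibberellane numbers of the carbons they become in the target. α is the face of C19, C20 and the lactone oxygen; β is the face of C18, H5, H9 and the two hydroxyls. Compounds 1, 2, 8 and 14 are taken as purchased.

## The problem

Compound 34 is a C20 gibberellin-type diacid. A cyclohexane (ring A) is trans-fused to a cyclopentane (ring B), which shares the C8–C9 bond with a bicyclo[3.2.1]octane (rings C and D), and the C20 carboxyl on C10 is closed as a δ-lactone onto the C12 oxygen. There are ten stereocentres (C2, C3, C4, C5, C6, C8, C9, C10, C12, C13); three are quaternary (C4, C8, C10), and C4 and C10 each carry a carboxyl carbon on the α face. C5, the one hydrogen-bearing carbon between the two quaternary ring A carbons, can control C4 and C10 if both are made by enolate alkylation. Ring A can then control C9, C9 controls C8, C8 fixes C13 through the bridge, and C6 and C12 are open to thermodynamic or intramolecular control. The C16 methylene does not survive borane, osmium reagents or strong acid; the lactone and cis-diol limit base and hydride; a C5 hydrogen next to a C6 carbonyl can epimerize; and the axial C19 ester on quaternary C4 cannot be saponified normally. The enabling feature is that oxygenated C12 lies three carbons from quaternary C8 (C8–C9–C11–C12) and that C8 and C13 flank C14 in ring D. An enal C9=C11–C12=O on ring A and a ring D cyclopentanone with its carbonyl at C14 therefore map onto the bonds C8–C9 and C12–C13, so rings B and C can close in one Michael–aldol operation.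

## Retrosynthesis

**End game (34 back to 30).** The last bonds made are C16=C17 and the O–H and CO2H groups released from protection. The methylene is introduced by Wittig reaction on ketone 31 only after all borane and oxidation chemistry is over, and C16 is carried as a ketal until then (30). The C19 methyl ester of 32 is cleaved at the methyl carbon, and the acetonide of 33 goes last under dilute acid. These steps remove no complexity but let one ester and one acetonide serve from step 5 onward.

**C6–C7 (30 back to 24).** The C7 carboxyl is cut from C6, leading to ketone 24. Carbonylation of an enol triflate would be shorter but passes through a C5=C6 alkene and erases C5. Methylenation (25), hydroboration (27), oxidation and equilibration of the aldehyde (29) leave C5 untouched and set C6 under thermodynamic control. The forward steps need a small, non-basic methylene donor for a very crowded ketone.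

**C14 oxygen and the lactone (24 back to 20).** Ketone 24 comes from alcohol 22 through thionocarbonate 23 by radical deoxygenation, and 22 from diol 21 by closing C12–O onto C20. Diol 21 comes from hydroxy diketone 20 by a hydroxyl-directed reduction. The C12 hydroxyl thus first tells the C14 ketone apart from the C6 ketone and then becomes the lactone oxygen. The forward steps need the C12 hydroxyl on the α face, axial and next to both C14 and C20.

**Key disconnection (20 back to 18).** C8–C9 and C12–C13 are cut together. This removes rings B and C, the quaternary C8 and four stereocentres, and leaves ring A with an enal on C10 and a 2-acylcyclopentanone on C5 (18). Cutting only one of the two bonds would leave a bridged or spiro intermediate that is no easier to make. The forward reaction must add C8, not C13, to C9, and must then enolize C14 toward C13 without losing the C16 ketal.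

**C6–C8 (18 back to 13 and 14).** The β-diketone is cut between C6 and C8. The bond is made by aldol addition of the enolate of ketal ketone 14 to aldehyde 13 (15) and oxidation (16); an acid chloride flanked by two quaternary carbons would be a poor acylating agent. The enal is kept as an allylic acetate until after this coupling (17, then 18). The forward step needs enolization of 14 away from the ketal.

**C9–C10 and the three-carbon arm (13 back to 7 and 8).** The C10 quaternary centre is cut at C9–C10. The ester enolate of 7 adds to acrolein (8), the adduct 9 is acetylated (10), and a 1,3-acetate shift gives the (E)-allylic acetate 11 in the enal oxidation pattern. Allyl halides would give a CH2 at C9. The C6 acid, kept as a carboxylate so that H5 is not acidic, is then reduced to aldehyde 13 through acid chloride 12. The forward aldol must enter from the β face.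

**C4 methyl and the diol (7 back to 4).** C4–C18 is cut (methylation of the allylic ester enolate of 4 gives 5), and the diol (6, acetonide 7) comes from the C2=C3 alkene. Methylation must precede dihydroxylation, because only the allylic activation distinguishes H4 from H10.

**Ring A (4 back to 3, 1 and 2).** Hemiester 4 is cut to anhydride 3 and then to diene ester 1 and maleic anhydride 2 (bonds C4–C5 and C1–C10). The Diels–Alder reaction supplies all ring A carbons with C19, C6 and C20 in place. Only C5 must be controlled absolutely, since C4 and C10 are re-set through enolates. An alkaloid-catalysed methanolysis of racemic 3 is asked to deliver one enantiomer with C6 free and C20 esterified.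

## Roads not taken

**Alternative 1: intramolecular Diels–Alder closing rings A and B.**
- Cut: C5–C10 and C3–C4.
- Forward step: triene A1 holds the finished C/D bicycle and lactone, with a C10=C1–C2=C3 bis(silyloxy)diene exocyclic to the lactone and a (Z)-2-methylenoate on C6. On heating it closes to cycloadduct A2.
- Merits: two quaternary carbons (C4, C10) and four stereocentres are set at once, the C2/C3 oxygens arrive with the diene, and the methylene and C6 ester are already present. After the key step little remains, which is clearly better than the eleven steps the chosen plan needs after its key step.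
- Weak points: the diene terminus C10 is fully substituted, so one substituent must point into the diene cleft and the s-cis form is hard to reach; both new bonds join crowded carbons. The C1=C2 enol ether of A2 must be hydrolysed and the C2 ketone reduced from the shielded α face to give the 2β-alcohol. A1 itself needs five stereocentres of the C/D lactone that this key step does not help to make.
- Comparison: the chosen plan sets against the shorter end game that its key step builds the hardest part, the bridged bicycle with C8, from two monocyclic pieces, and that ring A comes from cheap materials by predictable enolate chemistry.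

**Alternative 2: tethered trimethylenemethane [3+2] building rings C and D.**
- Cut: C13–C14 and C8–C15.
- Forward step: precursor A3 is the ring A/B lactone with an exocyclic C8=C14 enone and a silyl allylic carbonate on C12. Pd(PPh3)4 (zerovalent palladium) generates the trimethylenemethane unit, whose C13 terminus adds to C14; the C8 enolate then closes on C15 to give keto lactone A4.
- Merits: C14 is formed as CH2 and C16=C17 is formed directly, so neither a deoxygenation nor a late methylenation is needed. In redox economy on rings C and D this road is better than the chosen one.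
- Weak points: substituted trimethylenemethane–palladium units equilibrate and can bond through the wrong terminus; the α-methylene ketone of A3 is prone to self-addition; the lactone and the C12 centre must exist before ring C. The C6 ketone of A4 still needs the same homologation as in the chosen plan.
- Comparison: the chosen plan has the closer precedent for its key step and a purchased ring D piece, and pays with four steps to remove the C14 oxygen and unmask C16.

**Alternative 3: gold enyne cyclization trapped by the C20 acid.**
- Cut: C13–C16 and C12–O.
- Forward step: enyne acid A5 is a ring A/B/C tricycle with a C12=C13 alkene, a propargyl group on C8 and a free C20 acid. With Ph3PAuNTf2 (monovalent gold) the alkene attacks the activated alkyne through C13 and the acid adds to C12, giving A6, the acetonide dimethyl ester of the target.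
- Merits: ring D, the lactone, the methylene, C12 and C13 are formed in one late step, and the anti addition across C12=C13 matches the β propargyl group and the α carboxyl. A6 is two deprotections from 34, the best end game of all four plans.
- Weak points: the positive charge develops at a secondary, unstabilized C12, so hydride shift or elimination can outrun capture. All of C4, C5, C6, C8, C9 and C10, including the quaternary C8, must be made beforehand without help from a ring-forming step.
- Comparison: the chosen plan creates C8, C9, C12 and C13 together with rings B and C, which is what it sets against the shorter finish of this road.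

Key step: step 13

## Route

Step 1
Reactants: 1 methyl (2E)-penta-2,4-dienoate; 2 maleic anhydride
Product: 3 racemic all-cis anhydride, methyl 1,3-dioxo-1,3,3a,4,7,7a-hexahydro-2-benzofuran-4-carboxylate with the ester cis to the anhydride ring
Conditions: toluene, BHT (cat.), 90 °C
Reagents that add atoms: none
Why: Thermal Diels–Alder reaction of a 1-substituted butadiene with a very reactive cyclic dienophile; the endo transition state places the C4 ester cis to both anhydride carbons (relative configuration of C4, C5, C10), and only C5 has to persist because C4 and C10 are later re-set through their enolates.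

Step 2
Reactants: 3 racemic all-cis anhydride
Product: 4 hemiester, all-cis 2,6-bis(methoxycarbonyl)cyclohex-3-ene-1-carboxylic acid (4α- and 10α-CO2Me, 5α-CO2H, C2=C3)
Conditions: (DHQD)2AQN (10 mol %), MeOH (10 equiv), Et2O, −20 °C; separation from the regioisomeric hemiester
Reagents that add atoms: methanol, CO
Why: Cinchona alkaloid-catalysed alcoholysis of a cyclic anhydride run as a parallel kinetic resolution; by analogy with meso cis-cyclohex-4-ene-1,2-dicarboxylic anhydride the quinidine-derived catalyst should deliver methanol to the carbonyl that is C20 in the wanted enantiomer (also the less hindered one) and C6 in the other, so the two enantiomers end as separable regioisomers and C5 is fixed absolutely.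

Step 3
Reactants: 4 hemiester
Product: 5 4β-methyl hemiester, 2,6-bis(methoxycarbonyl)-2-methylcyclohex-3-ene-1-carboxylic acid with the methyl trans to the three carboxyl carbons
Conditions: LiN(i-Pr)2 (2.2 equiv), THF, −78 °C; MeI, −78 to −20 °C
Reagents that add atoms: iodomethane, CI
Why: Alkylation of an ester dienolate at its α-carbon; after the carboxylate, H4 (ester α and allylic) is removed in preference to H10, the C5 carboxylate keeps H5 non-acidic, and iodomethane enters anti to the adjacent C5 carboxylate, giving C18 β and C19 α.

Step 4
Reactants: 5 4β-methyl hemiester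
Product: 6 2β,3β-diol acid, 3,4-dihydroxy-2,6-bis(methoxycarbonyl)-2-methylcyclohexane-1-carboxylic acid with both hydroxyls cis to the methyl
Conditions: OsO4 (2 mol %), N-methylmorpholine N-oxide, acetone/H2O, rt
Reagents that add atoms: osmium tetroxide, O=[Os](=O)(=O)=O; N-methylmorpholine N-oxide (oxygen source), C[N+]1([O-])CCOCC1
Why: Catalytic syn-dihydroxylation; the α face carries all three carboxyl groups (in either half-chair a pseudoaxial C19 ester or an axial C6 carboxylate blocks it), so osmylation should occur on the β face and set C2 and C3 cis to the methyl.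

Step 5
Reactants: 6 2β,3β-diol acid
Product: 7 acetonide acid (2β,3β-O-isopropylidene derivative of 6)
Conditions: 2-methoxypropene, PPTS (cat.), CH2Cl2, 0 °C to rt
Reagents that add atoms: 2-methoxypropene, C=C(C)OC
Why: Acetonide formation on a cis-1,2-diol under mild acid; the enol ether reagent avoids the methanol-rich medium that could esterify the C6 acid.

Step 6
Reactants: 7 acetonide acid; 8 acrolein
Product: 10 C9 acetate of the acrolein adduct (10β-(1-acetoxyprop-2-enyl); C9 epimers), via hydroxy acid 9 (not isolated)
Conditions: LiN(i-Pr)2 (2.3 equiv), THF, −78 °C; acrolein, −78 °C; Ac2O, −78 to 0 °C; aqueous work-up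
Reagents that add atoms: acetic anhydride, CC(=O)OC(C)=O
Why: Aldol 1,2-addition of a tetrasubstituted lithium ester enolate to acrolein with in situ O-acetylation, which blocks retro-aldol cleavage; the exocyclic enolate is attacked equatorially from the β face because the axial C19 ester (1,3) and the C5 carboxylate shield the α face, as in alkylations of cyclohexane-1,3-dicarboxylate enolates, so C9 ends β and C20 α.

Step 7
Reactants: 10 C9 acetate
Product: 11 (E)-allylic acetate acid (10β-[(E)-3-acetoxyprop-1-enyl])
Conditions: PdCl2(MeCN)2 (5 mol %), THF, rt
Reagents that add atoms: none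
Why: Divalent palladium-catalysed [3,3] shift of an allylic acetate through a cyclic acetoxonium intermediate; the equilibrium favours the disubstituted alkene with a primary acetate, the E isomer is expected, and the C9 stereocentre disappears.

Step 8
Reactants: 11 (E)-allylic acetate acid
Product: 13 ring A aldehyde (5α-formyl), via acid chloride 12 (not isolated)
Conditions: 1-chloro-N,N,2-trimethylprop-1-enylamine, CH2Cl2, 0 °C; LiAlH(Ot-Bu)3, THF, −78 °C
Reagents that add atoms: none
Why: Neutral conversion of the acid to its chloride and partial reduction with the hindered alkoxyaluminium hydride, which stops at the aldehyde and leaves methyl esters, the acetate and the acetonide alone; no free C6 alcohol arises that could lactonize onto C19 or C20.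

Step 9
Reactants: 13 ring A aldehyde; 14 1,4-dioxaspiro[4.4]nonan-7-one
Product: 15 aldol adduct (C6 carbinol joined to C8 of the ring D ketal ketone; C6 and C8 epimers)
Conditions: 14, LiN(i-Pr)2, THF, −78 °C; then 13, −78 °C; aq. NH4Cl at −78 °C
Reagents that add atoms: none
Why: Aldol addition of a kinetic lithium enolate; the amide base should remove the C8 proton of 14, not the neopentyl C13 proton next to the ketal, and an aldehyde is the least demanding electrophile for the crowded C6 position; the new centres are removed in step 10.

Step 10
Reactants: 15 aldol adduct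
Product: 16 6,14-diketone (2-acylcyclopentanone, enolized; C8 labile)
Conditions: Dess–Martin periodinane, NaHCO3, CH2Cl2, rt
Reagents that add atoms: none
Why: Dess–Martin oxidation of a β-hydroxy ketone to the 1,3-diketone under neutral conditions that avoid retro-aldol cleavage.

Step 11
Reactants: 16 6,14-diketone
Product: 17 allylic alcohol (10β-[(E)-3-hydroxyprop-1-enyl])
Conditions: K2CO3, MeOH, 0 °C
Reagents that add atoms: none
Why: Base-catalysed transesterification of a primary allylic acetate; the β-diketone is protected as its enolate and the C19 and C20 esters on quaternary carbons are too hindered to exchange.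

Step 12
Reactants: 17 allylic alcohol
Product: 18 enal (10β-[(E)-3-oxoprop-1-enyl] with the C5 acyl link to the ring D ketal dione), the key-step precursor
Conditions: MnO2 (activated, excess), CH2Cl2, rt; filtered and used at once
Reagents that add atoms: none
Why: MnO2 oxidation selective for the allylic alcohol under neutral heterogeneous conditions, tolerated by the enolized β-diketone, the ketal and the acetonide.

Step 13
Reactants: 18 enal
Product: 20 hydroxy diketone tetracarbocycle (rings A–D; C6 and C14 ketones; 12α-OH; C16 ketal), via Michael adduct 19 (not isolated)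
Conditions: pyrrolidine (0.3 equiv), AcOH (0.3 equiv), CH2Cl2, 0 °C to rt
Reagents that add atoms: none
Why: Pyrrolidine converts the enal into its iminium ion, the enol of the 6,14-dione adds through C8 to C9, hydrolysis gives aldehyde 19, and the C14 ketone, now enolizable only toward C13, adds to C12. The closest known reaction type is the amine-catalysed Michael–aldol domino of 2-acylcycloalkanones and cyclic β-keto esters with enals to 2-hydroxybicyclo[3.2.1]octan-8-ones; here the Michael half is intramolecular. Ring B closes 5-exo-trig and is trans-fused because the C9 and C6 arms are diequatorial on ring A. Ring C closes by a 6-(enolexo)-exo-trig aldol that creates the one-carbon bridge C14. C9 is set with the C11 arm pseudo-equatorial on the new cyclopentane and cis to the angular C20 ester, the favoured place for a substituent next to the angular carbon of a trans-hydrindane, and the reversible Michael step lets this preference operate. Both C8 epimers interconvert by retro-Michael reaction, only the one with C14 cis to C11 can reach C12, and C13 follows from the bridge. C12 is set by a chair transition state in which the enol hydroxyl hydrogen-bonds to the aldehyde oxygen, so the hydroxyl ends axial, syn to C14 and next to the C20 ester. The step needs C8, not C13, as the Michael donor (secured by the 1,3-dicarbonyl acidity), survival of the ketal and of C5 (buffered amine salt, no free strong base), and the α hydroxyl.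

Step 14
Reactants: 20 hydroxy diketone
Product: 21 12α,14-diol (14-OH syn to the C15–C16 bridge; C6 ketone intact)
Conditions: Me4NBH(OAc)3, MeCN/AcOH, −20 °C to rt
Reagents that add atoms: none
Why: Evans–Saksena hydroxyl-directed reduction; the axial C12 hydroxyl binds the triacetoxyborohydride and delivers hydride to the adjacent C14 carbonyl from the side of the three-carbon bridge, while the C6 ketone, which has no β-hydroxyl, is not reduced by this weak hydride.

Step 15
Reactants: 21 12α,14-diol
Product: 22 20→12 lactone with free 14-OH
Conditions: CSA (10 mol %), toluene, 5 Å molecular sieves, 60 °C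
Reagents that add atoms: none
Why: Acid-catalysed lactonization; the axial C12 hydroxyl and the axial C10 substituent are 1,3-related on chair ring C, so the six-membered lactone closes readily, whereas the 14-hydroxyl points away from C20; acid is chosen over base to avoid retro-aldol cleavage of C8–C14.

Step 16
Reactants: 22 lactone alcohol
Product: 23 14-O-(phenoxythiocarbonyl) derivative
Conditions: PhOC(S)Cl, pyridine, DMAP (cat.), CH2Cl2, rt
Reagents that add atoms: O-phenyl chlorothionoformate, S=C(Cl)Oc1ccccc1
Why: Thionocarbonate formation under weakly basic conditions, which avoids the alkoxide that could trigger retro-aldol cleavage toward the C6 ketone.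

Step 17
Reactants: 23 thionocarbonate
Product: 24 14-deoxy keto lactone (C14 H2; C6 ketone; C16 ketal)
Conditions: Bu3SnH (5 equiv, 0.5 M), AIBN (cat.), toluene, 90 °C
Reagents that add atoms: none
Why: Barton–McCombie deoxygenation of a secondary alcohol; the high stannane concentration makes hydrogen transfer to the C14 radical faster than a 1,2-acyl shift toward the neighbouring C6 ketone.

Step 18
Reactants: 24 14-deoxy keto lactone
Product: 25 6-methylene lactone (C6=C7)
Conditions: Zn, CH2Br2, TiCl4, THF/CH2Cl2, 0 °C to rt
Reagents that add atoms: dibromomethane, BrCBr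
Why: Methylenation with the zinc/titanium gem-dimetallic reagent, which is non-basic and small, reacts with hindered enolizable ketones without epimerizing the α-centre (C5) and leaves esters and lactones alone at this temperature.

Step 19
Reactants: 25 6-methylene lactone
Product: 27 6-epi C7 alcohol (6α-hydroxymethyl; H6 β), via alkylborane 26 (not isolated)
Conditions: BH3·THF, THF, 0 °C to rt; then 30% H2O2, aq. NaHCO3, 0 °C to rt
Reagents that add atoms: hydrogen peroxide, OO
Why: Hydroboration–oxidation of a 1,1-disubstituted alkene; boron goes to the terminal C7 and hydrogen to C6, expected from the β face because the lactone bridge and the axial C19 ester cover the α face, which gives the 6-epi alcohol that step 20 corrects.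

Step 20
Reactants: 27 6-epi C7 alcohol
Product: 29 6β aldehyde (C7 formyl β; H6 α), via 6-epi aldehyde 28 (not isolated)
Conditions: Dess–Martin periodinane, NaHCO3, CH2Cl2, rt; then DBU (0.2 equiv), rt
Reagents that add atoms: none
Why: Dess–Martin oxidation followed by base equilibration of the aldehyde α-centre; the formyl group should move from the α face, where it is cis to C4 and C14, to the β face next to H5, so C6 is set under thermodynamic control.

Step 21
Reactants: 29 6β aldehyde
Product: 30 C7 acid (6β-CO2H; C19 methyl ester; ketal; acetonide)
Conditions: NaClO2, NaH2PO4, 2-methylbut-2-ene, t-BuOH/H2O, rt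
Reagents that add atoms: sodium chlorite, [Na+].[O-]Cl=O
Why: Pinnick oxidation, which does not epimerize the α-centre and tolerates the lactone, ketal and acetonide at buffered pH.

Step 22
Reactants: 30 C7 acid
Product: 31 16-ketone (ketal removed; acetonide kept)
Conditions: PPTS (cat.), acetone/H2O (10:1), 55 °C
Reagents that add atoms: water, O
Why: Acid-catalysed transketalization in wet acetone; the dioxolane of the C16 ketone is exchanged while the large excess of acetone holds the 2,3-acetonide in place.

Step 23
Reactants: 31 16-ketone
Product: 32 16-methylene acid (C16=C17; C19 methyl ester; acetonide)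
Conditions: Ph3PCH3Br, KOt-Bu (excess), THF, 0 °C to rt
Reagents that add atoms: methyltriphenylphosphonium bromide, C[P+](c1ccccc1)(c1ccccc1)c1ccccc1.[Br-]
Why: Wittig methylenation of a cyclopentanone flanked by a bridgehead; the first equivalent of ylide deprotonates the C7 acid, and the carboxylate, ester and δ-lactone do not react with the non-stabilized ylide.

Step 24
Reactants: 32 16-methylene acid
Product: 33 acetonide diacid (C7 and C19 acids)
Conditions: n-PrSLi (from n-PrSH, n-BuLi), HMPA, rt; aq. citric acid work-up
Reagents that add atoms: none
Why: SN2 demethylation; the thiolate attacks the methyl carbon, so the shielded axial C19 carbonyl need not be approached, and the secondary, hindered C12–O carbon of the lactone and the unactivated methylene are left alone.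

Step 25
Reactants: 33 acetonide diacid
Product: 34 target diacid
Conditions: AcOH/H2O (4:1), 45 °C
Reagents that add atoms: none
Why: Acid hydrolysis of the acetonide under conditions mild enough for the exocyclic methylene and the lactone.

## Compound list

1 | methyl (2E)-penta-2,4-dienoate | C=C/C=C/C(=O)OC | starting material
2 | maleic anhydride | O=C1OC(=O)C=C1 | starting material
3 | racemic all-cis Diels–Alder anhydride, methyl 1,3-dioxo-1,3,3a,4,7,7a-hexahydro-2-benzofuran-4-carboxylate, ester cis to the anhydride ring (both enantiomers shown) | [C@H]1(C(=O)OC2=O)CC=C[C@@H](C(=O)OC)[C@H]12.[C@@H]1(C(=O)OC2=O)CC=C[C@H](C(=O)OC)[C@@H]12 | intermediate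
4 | hemiester, all-cis 2,6-bis(methoxycarbonyl)cyclohex-3-ene-1-carboxylic acid (4α- and 10α-CO2Me, 5α-CO2H) | [C@H]1(C(=O)OC)CC=C[C@@H](C(=O)OC)[C@H]1C(=O)O | intermediate
5 | 2,6-bis(methoxycarbonyl)-2-methylcyclohex-3-ene-1-carboxylic acid, three carboxyl carbons cis, methyl trans to them (4β-Me) | [C@H]1(C(=O)OC)CC=C[C@@](C)(C(=O)OC)[C@H]1C(=O)O | intermediate
6 | 3,4-dihydroxy-2,6-bis(methoxycarbonyl)-2-methylcyclohexane-1-carboxylic acid, hydroxyls cis to the methyl (2β,3β-diol) | [C@H]1(C(=O)OC)C[C@H](O)[C@H](O)[C@@](C)(C(=O)OC)[C@H]1C(=O)O | intermediate
7 | 2β,3β-acetonide of 6 (acetonide acid) | [C@H]1(C(=O)OC)C[C@H](OC(C)(C)O2)[C@H]2[C@@](C)(C(=O)OC)[C@H]1C(=O)O | intermediate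
8 | acrolein | C=CC=O | starting material
9 | hydroxy acid, 7 with a 1-hydroxyprop-2-enyl group on the β face of C10 (C9 epimers) | C=CC(O)[C@]1(C(=O)OC)C[C@H](OC(C)(C)O2)[C@H]2[C@@](C)(C(=O)OC)[C@H]1C(=O)O | intermediate
10 | C9 acetate of 9 (10β-(1-acetoxyprop-2-enyl); C9 epimers) | C=CC(OC(C)=O)[C@]1(C(=O)OC)C[C@H](OC(C)(C)O2)[C@H]2[C@@](C)(C(=O)OC)[C@H]1C(=O)O | intermediate
11 | (E)-allylic acetate acid (10β-[(E)-3-acetoxyprop-1-enyl]; 5α-CO2H) | CC(=O)OC/C=C/[C@]1(C(=O)OC)C[C@H](OC(C)(C)O2)[C@H]2[C@@](C)(C(=O)OC)[C@H]1C(=O)O | intermediate
12 | acid chloride of 11 | CC(=O)OC/C=C/[C@]1(C(=O)OC)C[C@H](OC(C)(C)O2)[C@H]2[C@@](C)(C(=O)OC)[C@H]1C(=O)Cl | intermediate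
13 | ring A aldehyde (5α-formyl) | CC(=O)OC/C=C/[C@]1(C(=O)OC)C[C@H](OC(C)(C)O2)[C@H]2[C@@](C)(C(=O)OC)[C@H]1C=O | intermediate
14 | 1,4-dioxaspiro[4.4]nonan-7-one | O=C1CCC2(C1)OCCO2 | starting material
15 | aldol adduct, C6 carbinol bonded to C8 of the ring D ketal ketone (C6 and C8 epimers) | CC(=O)OC/C=C/[C@]1(C(=O)OC)C[C@H](OC(C)(C)O2)[C@H]2[C@@](C)(C(=O)OC)[C@H]1C(O)C1C(=O)CC2(OCCO2)C1 | intermediate
16 | 6,14-diketone with allylic acetate (C8 labile) | CC(=O)OC/C=C/[C@]1(C(=O)OC)C[C@H](OC(C)(C)O2)[C@H]2[C@@](C)(C(=O)OC)[C@H]1C(=O)C1C(=O)CC2(OCCO2)C1 | intermediate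
17 | 6,14-diketone with free (E)-allylic alcohol | OC/C=C/[C@]1(C(=O)OC)C[C@H](OC(C)(C)O2)[C@H]2[C@@](C)(C(=O)OC)[C@H]1C(=O)C1C(=O)CC2(OCCO2)C1 | intermediate
18 | enal, key-step precursor (10β-[(E)-3-oxoprop-1-enyl]; C5 acyl link to the ring D ketal dione) | O=C/C=C/[C@]1(C(=O)OC)C[C@H](OC(C)(C)O2)[C@H]2[C@@](C)(C(=O)OC)[C@H]1C(=O)C1C(=O)CC2(OCCO2)C1 | intermediate
19 | Michael adduct, ring B closed, C8 quaternary with C14 cis to the C11 arm, H9 β, free C12 aldehyde | O1CCOC12C[C@]3(C(=O)C2)[C@@H](CC=O)[C@]2(C(=O)OC)C[C@H](OC(C)(C)O5)[C@H]5[C@@](C)(C(=O)OC)[C@H]2C3=O | intermediate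
20 | hydroxy diketone tetracarbocycle (C6 and C14 ketones, 12α-OH, C16 ketal) | O1CCOC12C[C@]34C(=O)[C@H]2[C@@H](O)C[C@H]3[C@]3(C(=O)OC)C[C@H](OC(C)(C)O5)[C@H]5[C@@](C)(C(=O)OC)[C@H]3C4=O | intermediate
21 | 12α,14-diol (14-OH syn to the C15–C16 bridge), C6 ketone | O1CCOC12C[C@]34[C@H](O)[C@H]2[C@@H](O)C[C@H]3[C@]3(C(=O)OC)C[C@H](OC(C)(C)O5)[C@H]5[C@@](C)(C(=O)OC)[C@H]3C4=O | intermediate
22 | 20→12 lactone with 14-OH, C6 ketone | O1CCOC12C[C@]34[C@H](O)[C@H]2[C@@H]2C[C@H]3[C@@]3(C[C@H](OC(C)(C)O5)[C@H]5[C@@](C)(C(=O)OC)[C@H]3C4=O)C(=O)O2 | intermediate
23 | 14-O-(phenoxythiocarbonyl) derivative of 22 | O1CCOC12C[C@]34[C@H](OC(=S)Oc6ccccc6)[C@H]2[C@@H]2C[C@H]3[C@@]3(C[C@H](OC(C)(C)O5)[C@H]5[C@@](C)(C(=O)OC)[C@H]3C4=O)C(=O)O2 | intermediate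
24 | 14-deoxy keto lactone (C6 ketone, C16 ketal) | O1CCOC12C[C@]34C[C@H]2[C@@H]2C[C@H]3[C@@]3(C[C@H](OC(C)(C)O5)[C@H]5[C@@](C)(C(=O)OC)[C@H]3C4=O)C(=O)O2 | intermediate
25 | 6-methylene lactone | O1CCOC12C[C@]34C[C@H]2[C@@H]2C[C@H]3[C@@]3(C[C@H](OC(C)(C)O5)[C@H]5[C@@](C)(C(=O)OC)[C@H]3C4=C)C(=O)O2 | intermediate
26 | C7 alkylborane (6α-CH2BH2, H6 β) | O1CCOC12C[C@]34C[C@H]2[C@@H]2C[C@H]3[C@@]3(C[C@H](OC(C)(C)O5)[C@H]5[C@@](C)(C(=O)OC)[C@H]3[C@H]4CB)C(=O)O2 | intermediate
27 | 6-epi C7 alcohol (6α-CH2OH, H6 β) | O1CCOC12C[C@]34C[C@H]2[C@@H]2C[C@H]3[C@@]3(C[C@H](OC(C)(C)O5)[C@H]5[C@@](C)(C(=O)OC)[C@H]3[C@H]4CO)C(=O)O2 | intermediate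
28 | 6-epi aldehyde (6α-CHO) | O1CCOC12C[C@]34C[C@H]2[C@@H]2C[C@H]3[C@@]3(C[C@H](OC(C)(C)O5)[C@H]5[C@@](C)(C(=O)OC)[C@H]3[C@H]4C=O)C(=O)O2 | intermediate
29 | 6β aldehyde (natural C6 configuration) | O1CCOC12C[C@]34C[C@H]2[C@@H]2C[C@H]3[C@@]3(C[C@H](OC(C)(C)O5)[C@H]5[C@@](C)(C(=O)OC)[C@H]3[C@@H]4C=O)C(=O)O2 | intermediate
30 | C7 acid (6β-CO2H, C19 methyl ester, C16 ketal, acetonide) | O1CCOC12C[C@]34C[C@H]2[C@@H]2C[C@H]3[C@@]3(C[C@H](OC(C)(C)O5)[C@H]5[C@@](C)(C(=O)OC)[C@H]3[C@@H]4C(=O)O)C(=O)O2 | intermediate
31 | 16-ketone (C7 acid, C19 methyl ester, acetonide) | O=C1C[C@]23C[C@H]1[C@@H]1C[C@H]2[C@@]2(C[C@H](OC(C)(C)O4)[C@H]4[C@@](C)(C(=O)OC)[C@H]2[C@@H]3C(=O)O)C(=O)O1 | intermediate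
32 | 16-methylene compound (C7 acid, C19 methyl ester, acetonide) | C=C1C[C@]23C[C@H]1[C@@H]1C[C@H]2[C@@]2(C[C@H](OC(C)(C)O4)[C@H]4[C@@](C)(C(=O)OC)[C@H]2[C@@H]3C(=O)O)C(=O)O1 | intermediate
33 | acetonide diacid | C=C1C[C@]23C[C@H]1[C@@H]1C[C@H]2[C@@]2(C[C@H](OC(C)(C)O4)[C@H]4[C@@](C)(C(=O)O)[C@H]2[C@@H]3C(=O)O)C(=O)O1 | intermediate
34 | CNP0212122.1, 2β,3β-dihydroxy C20 gibberellin 7,19-dioic acid 20→12 lactone | C=C1C[C@]23C[C@H]1[C@@H]1C[C@H]2[C@@]2(C[C@H](O)[C@H](O)[C@@](C)(C(=O)O)[C@H]2[C@@H]3C(=O)O)C(=O)O1 | target

## Step count and least certain steps

Total: 25 steps. Longest linear sequence: 25 steps (1 to 34; ketone 14 enters at step 9).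

**Step 13 (key step).** The most likely failure is loss of the C16 ketal by β-elimination once the C14 ketone enolizes toward C13, or stalling after the Michael closure because that enol forms slowly; either way ring C does not close. Attack on the other face of the enal, giving the C9 epimer, is the second concern. The fallback gives up the one-pot domino: from 18, triethylamine alone should bring about the Michael closure to 19, which is isolated. The aldol is then run at −78 °C through the dibutylboron enolate of the C14 ketone (Bu2BOTf, i-Pr2NEt), a covalent enolate that can form only toward C13, is too weakly basic to expel the ketal oxygen, and adds to C12 through a closed chair, returning to the route at 20.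

**Step 2.** The catalyst may fail to override the inherent preference of both enantiomers of 3 for attack at the less hindered C20 carbonyl, so that both give the same regioisomer and 4 is obtained with low enantiomeric purity. The fallback is a classical resolution: from 3, uncatalysed methanolysis (MeOH, reflux) should open the C20 carbonyl to the racemic hemiester F1. Crystallization of its 1-phenylethylammonium salt F2 (made with the enantiomer of the amine that brings 4 out of solution) and acidification return to the route at 4.

**Step 6.** The crowded aldolate may revert before it is acetylated, acrolein may be consumed by conjugate addition and oligomerization, or attack may occur on the α face. The fallback forms the quaternary centre by an irreversible SN2 reaction: from 7, the same dianion is alkylated with allyl bromide to the 10β-allyl acid F3. Allylic oxidation of the terminal alkene (SeO2, t-BuOOH) then places the hydroxyl on C9 and gives 9, now isolated, which is acetylated (Ac2O, pyridine) to rejoin the route at 10.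

**Step 9.** Deprotonation of 14 may occur in part at C13, between the carbonyl and the ketal, followed by β-elimination of the ketal; the doubly neopentyl aldehyde 13 may also add slowly and revert. The fallback uses an enolate whose position is fixed by its origin: the enone 1,4-dioxaspiro[4.4]non-8-en-7-one F4 is reduced in conjugate fashion ([(Ph3P)CuH]6 (cat.), silane, then Me3SiCl) to the silyl enol ether F5, whose double bond can only lie between C8 and C14. MeLi releases the lithium enolate, which is added to 13 at −78 °C to rejoin the route at 15.

**Step 14.** Hydride transfer within the C12 alkoxyborohydride may be too slow at the crowded bridging carbonyl, or the C12 hydroxyl may close onto C20 in the acidic medium before it has directed the reduction. The fallback reverses the order of the two events: from 20, acid-catalysed lactonization (CSA, toluene) gives the 6,14-diketo lactone F6. NaBH4 at −40 °C should then reduce only the strained one-carbon-bridge ketone, from the face remote from the lactone bridge, to the 14-epimeric alcohol F7, and its thionocarbonate F8 is deoxygenated as in step 17 to rejoin the route at 24.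

**Step 18.** The C6 ketone, between quaternary C8 and a methine flanked by two quaternary carbons, may not react, or the Lewis acidic titanium reagent may open the ketal. The fallback uses a smaller carbon nucleophile and a rearrangement in place of methylenation and hydroboration: from 24, dimethylsulfonium methylide (Me3SI, n-BuLi, THF) gives the spiro-epoxide F9 (Corey–Chaykovsky reaction). BF3·OEt2 at −78 °C opens it at C6 and a 1,2-hydride shift (Meinwald rearrangement) gives the C7 aldehyde as a mixture of 28 and 29, which DBU equilibrates to rejoin the route at 29.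

## Further compounds

F0 | step 13 | none | none
F1 | step 2 | racemic hemiester (racemate of 4; both enantiomers shown) | [C@H]1(C(=O)OC)CC=C[C@@H](C(=O)OC)[C@H]1C(=O)O.[C@@H]1(C(=O)OC)CC=C[C@H](C(=O)OC)[C@@H]1C(=O)O
F2 | step 2 | 1-phenylethylammonium salt of 4 (one enantiomer of the amine, drawn without its configuration) | [C@H]1(C(=O)OC)CC=C[C@@H](C(=O)OC)[C@H]1C(=O)[O-].CC([NH3+])c1ccccc1
F3 | step 6 | 10β-allyl acetonide acid | C=CC[C@]1(C(=O)OC)C[C@H](OC(C)(C)O2)[C@H]2[C@@](C)(C(=O)OC)[C@H]1C(=O)O
F4 | step 9 | 1,4-dioxaspiro[4.4]non-8-en-7-one | O=C1C=CC2(OCCO2)C1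
F5 | step 9 | 7-(trimethylsilyloxy)-1,4-dioxaspiro[4.4]non-7-ene | C[Si](C)(C)OC1=CCC2(OCCO2)C1
F6 | step 14 | 6,14-diketo 20→12 lactone | O1CCOC12C[C@]34C(=O)[C@H]2[C@@H]2C[C@H]3[C@@]3(C[C@H](OC(C)(C)O5)[C@H]5[C@@](C)(C(=O)OC)[C@H]3C4=O)C(=O)O2
F7 | step 14 | 14-epimer of 22 (14-OH syn to the C9–C11–C12 bridge) | O1CCOC12C[C@]34[C@@H](O)[C@H]2[C@@H]2C[C@H]3[C@@]3(C[C@H](OC(C)(C)O5)[C@H]5[C@@](C)(C(=O)OC)[C@H]3C4=O)C(=O)O2
F8 | step 14 | 14-O-(phenoxythiocarbonyl) derivative of F7 | O1CCOC12C[C@]34[C@@H](OC(=S)Oc6ccccc6)[C@H]2[C@@H]2C[C@H]3[C@@]3(C[C@H](OC(C)(C)O5)[C@H]5[C@@](C)(C(=O)OC)[C@H]3C4=O)C(=O)O2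
F9 | step 18 | C6 spiro-epoxide (C7 β, oxygen α) | O1CCOC12C[C@]34C[C@H]2[C@@H]2C[C@H]3[C@@]3(C[C@H](OC(C)(C)O5)[C@H]5[C@@](C)(C(=O)OC)[C@H]3[C@]46CO6)C(=O)O2
A1 | alternative 1 | triene: C/D lactone with the C10=C1–C2=C3 bis(silyloxy)diene and the (Z)-2-methylenoate on C6 | C=C1C[C@]2([C@@H](C(=O)OC)/C=C(/C)C(=O)OC)C[C@H]1[C@@H]1C[C@H]2C(/C(=O)O1)=C/C(O[Si](C)(C)C(C)(C)C)=C/O[Si](C)(C)C(C)(C)C
A2 | alternative 1 | cycloadduct with C1=C2 silyl enol ether and C3 silyl ether | C=C1C[C@]23C[C@H]1[C@@H]1C[C@H]2[C@@]2(C=C(O[Si](C)(C)C(C)(C)C)[C@H](O[Si](C)(C)C(C)(C)C)[C@@](C)(C(=O)OC)[C@H]2[C@@H]3C(=O)OC)C(=O)O1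
A3 | alternative 2 | ring A/B lactone with C8=C14 enone and silyl allylic carbonate on C12 (C13 epimers) | C[Si](C)(C)CC(=C)C(OC(=O)OC)[C@@H]1C[C@@H]2C(=C)C(=O)[C@H]3[C@]2(C[C@H](OC(C)(C)O4)[C@H]4[C@@]3(C)C(=O)OC)C(=O)O1
A4 | alternative 2 | pentacyclic lactone with C6 ketone and C16=C17 methylene | C=C1C[C@]23C[C@H]1[C@@H]1C[C@H]2[C@@]2(C[C@H](OC(C)(C)O4)[C@H]4[C@@](C)(C(=O)OC)[C@H]2C3=O)C(=O)O1
A5 | alternative 3 | enyne acid: ring A/B/C tricycle with C12=C13 alkene, C8 propargyl group and free C20 acid | C#CC[C@]12CC=CC[C@H]1[C@]1(C(=O)O)C[C@H](OC(C)(C)O3)[C@H]3[C@@](C)(C(=O)OC)[C@H]1[C@@H]2C(=O)OC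
A6 | alternative 3 | target as acetonide dimethyl ester | C=C1C[C@]23C[C@H]1[C@@H]1C[C@H]2[C@@]2(C[C@H](OC(C)(C)O4)[C@H]4[C@@](C)(C(=O)OC)[C@H]2[C@@H]3C(=O)OC)C(=O)O1
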